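**Retrosynthetic overview**
1. Feature used: ring A carries para-related oxygens at C5 (OH) and C8 (OMe), with C6–H and C7–O between them. Its C4a=C8a edge is the unsubstituted C5=C6 bond of ring C taken alone, a 2-aryl-3-hydroxy-4-pyranone.
2. Last operations: MOM removal (3-O, 4'-O) ⇐ 7-O-prenylation ⇐ hydrogenolysis of a 7-O-benzyl ether.
3. Key disconnection C4a–C5: ring A ⇐ 3-benzyloxy-4-methoxy-4-(4-oxopyran-2-yl)cyclobutenone by thermal 4π opening and 6π closure. C5–C8 come from squaric acid.
4. Cyclobutenone ⇐ 6-iodopyranone (C–H zincation, iodination, I/Mg exchange) + benzyl semisquarate. Pyranone ⇐ furan + vanillin by Achmatowicz ring expansion, enone epoxidation (this supplies the missing oxidation level) and acid aromatisation.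
5. Ring order: B (bought with vanillin), then C (from furan), then A (last).

Key step: step 13

Remark: the target is achiral, so all sp3 centres of the intermediates are transient and these compounds are carried as racemates or diastereomer mixtures.

Step 1
Reactants: 1 vanillin (4-hydroxy-3-methoxybenzaldehyde)
Product: 2 3-methoxy-4-(methoxymethoxy)benzaldehyde
Conditions: MOMCl, K2CO3, acetone, 0 °C → rt
Reagents that add atoms: chloromethyl methyl ether (MOMCl), COCCl
Why: Williamson-type O-alkylation of the phenoxide masks the acidic OH so that the aldehyde can meet an organolithium, and no stereocentre is formed.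

Step 2
Reactants: 3 furan; 2 3-methoxy-4-(methoxymethoxy)benzaldehyde
Product: 5 (±)-furan-2-yl[3-methoxy-4-(methoxymethoxy)phenyl]methanol, via 2-lithiofuran 4 (not isolated)
Conditions: n-BuLi, THF, −78 → 0 °C; then 2, −78 °C; H2O quench
Reagents that add atoms: none
Why: α-Lithiation of furan is clean at C2 and the lithio species adds 1,2 to the aryl aldehyde, giving a racemic carbinol centre that is destroyed in step 6.

Step 3
Reactants: 5 (±)-furan-2-yl[3-methoxy-4-(methoxymethoxy)phenyl]methanol
Product: 6 6-hydroxy-2-[3-methoxy-4-(methoxymethoxy)phenyl]-2H-pyran-3(6H)-one (racemic, anomer mixture)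
Conditions: NBS (1.0 equiv), NaHCO3, THF–H2O 4:1, 0 °C
Reagents that add atoms: water, O
Why: Achmatowicz rearrangement, in which bromonium-induced hydration of the furan gives the ene-dione that closes through the carbinol oxygen to the six-membered lactol (anomeric configuration irrelevant), while the bicarbonate buffer shields the acid-labile carbinol and MOM ether.

Step 4
Reactants: 6 6-hydroxy-2-[3-methoxy-4-(methoxymethoxy)phenyl]-2H-pyran-3(6H)-one
Product: 7 6-methoxy-2-[3-methoxy-4-(methoxymethoxy)phenyl]-2H-pyran-3(6H)-one (diastereomer mixture)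
Conditions: MeI, Ag2O, CH2Cl2, rt, dark
Reagents that add atoms: iodomethane, CI
Why: Neutral Purdie methylation locks the lactol as its methyl acetal, so the ring cannot open to the ene-dione aldehyde in the alkaline peroxide of the next step, and the configuration at C6 is of no consequence.

Step 5
Reactants: 7 6-methoxy-2-[3-methoxy-4-(methoxymethoxy)phenyl]-2H-pyran-3(6H)-one
Product: 8 2-methoxy-4-[3-methoxy-4-(methoxymethoxy)phenyl]-3,7-dioxabicyclo[4.1.0]heptan-5-one (the 4,5-epoxide of 7, diastereomer mixture)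
Conditions: 30% H2O2, NaOH (cat), MeOH, 0 °C
Reagents that add atoms: hydrogen peroxide, OO
Why: Weitz–Scheffer nucleophilic epoxidation touches only the electron-poor enone and installs the oxygen at pyran C4, raising the ring to the oxidation level of a hydroxypyranone, which no mere isomerisation of the Achmatowicz product can reach; the new centres are erased in step 6.

Step 6
Reactants: 8 2-methoxy-4-[3-methoxy-4-(methoxymethoxy)phenyl]-3,7-dioxabicyclo[4.1.0]heptan-5-one
Product: 9 3-hydroxy-2-(4-hydroxy-3-methoxyphenyl)-4H-pyran-4-one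
Conditions: 1 M aq H2SO4, 1,4-dioxane, 90 °C
Reagents that add atoms: none
Why: Acid opens the α,β-epoxy ketone to the 3,4-dione enol, methanol is eliminated from C6 and C2–H enolises (the sequence known for maltol-type pyranones), which drives the ring to the conjugated 3-hydroxy-4-pyranone, and the aryl MOM ether is deliberately hydrolysed in the same pot.

Step 7
Reactants: 9 3-hydroxy-2-(4-hydroxy-3-methoxyphenyl)-4H-pyran-4-one
Product: 10 3-(methoxymethoxy)-2-[3-methoxy-4-(methoxymethoxy)phenyl]-4H-pyran-4-one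
Conditions: MOMCl (2.5 equiv), K2CO3, acetone, 0 °C → rt
Reagents that add atoms: chloromethyl methyl ether (MOMCl), COCCl
Why: Both acidic hydroxyls (enolic 3-OH and phenolic 4'-OH) are alkylated in one Williamson-type operation to acetals that tolerate the organometallic steps, the thermolysis and hydrogenolysis.

Step 8
Reactants: 10 3-(methoxymethoxy)-2-[3-methoxy-4-(methoxymethoxy)phenyl]-4H-pyran-4-one
Product: 12 6-iodo-3-(methoxymethoxy)-2-[3-methoxy-4-(methoxymethoxy)phenyl]-4H-pyran-4-one, via pyranonylzinc chloride 11 (not isolated)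
Conditions: TMPZnCl·LiCl (TMP = 2,2,6,6-tetramethylpiperidide), THF, 25 °C; then I2, THF, 0 °C
Reagents that add atoms: iodine, II
Why: C–H zincation with the mild zinc amide removes the most acidic ring proton, the one next to the ring oxygen, as established for C2–H of chromones, whereas a lithium amide bound to the carbonyl could deprotonate C5 and expel the ring oxygen by β-elimination; iodinolysis then fixes the site as a stable C–I bond.

Step 9
Reactants: 13 squaric acid
Product: 14 dibenzyl squarate (3,4-bis(benzyloxy)cyclobut-3-ene-1,2-dione)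
Conditions: BnOH, toluene, reflux, Dean–Stark
Reagents that add atoms: benzyl alcohol, OCc1ccccc1
Why: Squaric acid is a strong vinylogous acid that catalyses its own Fischer-type esterification once water is removed azeotropically.

Step 10
Reactants: 14 dibenzyl squarate
Product: 16 3-(benzyloxy)cyclobut-3-ene-1,2-dione (benzyl semisquarate), via hydroxycyclobutenone 15 (not isolated)
Conditions: LiAlH(OtBu)3, THF, −78 → −20 °C; then 2 M aq HCl, CH2Cl2, rt
Reagents that add atoms: water, O
Why: The bulky hydride adds once, 1,2, to one carbonyl of the symmetric diester, and acid then ionises the carbinol, water enters at the distal alkoxy carbon and benzyl alcohol leaves, which is the standard conversion of squarate 1,2-adducts into 3-alkoxycyclobutenediones.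

Step 11
Reactants: 12 6-iodo-3-(methoxymethoxy)-2-[3-methoxy-4-(methoxymethoxy)phenyl]-4H-pyran-4-one; 16 3-(benzyloxy)cyclobut-3-ene-1,2-dione
Product: 18 (±)-3-(benzyloxy)-4-hydroxy-4-{5-(methoxymethoxy)-6-[3-methoxy-4-(methoxymethoxy)phenyl]-4-oxo-4H-pyran-2-yl}cyclobut-2-en-1-one, via pyranonylmagnesium chloride 17 (not isolated)
Conditions: iPrMgCl·LiCl, THF, −40 °C; cannulate into 16, THF, −78 °C; aq NH4Cl
Reagents that add atoms: none
Why: Iodine–magnesium exchange, known for β-iodo-α,β-unsaturated carbonyl compounds, gives an α-oxygenated alkenylmagnesium without a β leaving group, and its 1,2-addition goes to the ketone-like carbonyl next to the C–OBn carbon because the other carbonyl is deactivated as a vinylogous ester; the new carbinol centre is racemic and is lost in step 13.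

Step 12
Reactants: 18 (±)-3-(benzyloxy)-4-hydroxy-4-{5-(methoxymethoxy)-6-[3-methoxy-4-(methoxymethoxy)phenyl]-4-oxo-4H-pyran-2-yl}cyclobut-2-en-1-one
Product: 19 (±)-3-(benzyloxy)-4-methoxy-4-{5-(methoxymethoxy)-6-[3-methoxy-4-(methoxymethoxy)phenyl]-4-oxo-4H-pyran-2-yl}cyclobut-2-en-1-one
Conditions: MeI, Ag2O, 4 Å MS, MeCN, rt, dark
Reagents that add atoms: iodomethane, CI
Why: Purdie methylation, the usual neutral etherification of 4-hydroxycyclobutenones, caps the tertiary alcohol without the risk, inherent in a methyl sulfonate ester, of O-alkylating the pyranone carbonyl to a 4-methoxypyrylium salt.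

Step 13
Reactants: 19 (±)-3-(benzyloxy)-4-methoxy-4-{5-(methoxymethoxy)-6-[3-methoxy-4-(methoxymethoxy)phenyl]-4-oxo-4H-pyran-2-yl}cyclobut-2-en-1-one
Product: 22 7-(benzyloxy)-5-hydroxy-8-methoxy-3-(methoxymethoxy)-2-[3-methoxy-4-(methoxymethoxy)phenyl]-4H-chromen-4-one, via dienylketene 20 (not isolated), via 4aH-chromene-4,5-dione tautomer 21 (not isolated)
Conditions: p-xylene (0.01 M, degassed), 138 °C, Ar
Reagents that add atoms: none
Why: Heating breaks the C1–C4 bond of the cyclobutenone in a conrotatory 4π electrocyclic opening, and the strong preference of an oxygen donor at C4 for outward rotation (torquoselectivity) sends OMe outward and the pyranonyl group inward, giving the (Z)-dienylketene 20 with its ketene carbon beside the pyranone C–H carbon. A thermal disrotatory 6π electrocyclisation over the ketene C=C, the C(OBn)=C(OMe) bond and the pyranone C=C then forms the C4a–C5 bond and closes the six-membered carbocycle, ring A, as the dione 21, whose tautomerisation to the chelated 5-phenol is irreversible. The closest known reaction type is the Moore rearrangement of 4-alkenyl- and 4-(hetero)aryl-4-alkoxycyclobutenones to hydroquinone monoethers; here the alkenyl arm is the β-alkoxy-enone bond of a 4-pyranone, whose reacting carbon is the nucleophilic α-carbon of a vinylogous ester and is therefore matched to the electrophilic ketene carbon, while the low aromaticity of the pyranone keeps the cost of closure below that of a benzene ring. No stereocentre survives, since C4 of 19 becomes sp2 on opening and C4a of 21 on enolisation. Site selectivity is built in because the inward group offers only one carbon neighbour (the other is the ring oxygen), and the atom map ketene C=O → 5-OH, vinyl CH → C6–H, C–OBn → C7, C–OMe → C8 places the 8-methoxy group next to O1. The methyl ether stops the product at the hydroquinone monoether stage, and high dilution in degassed solvent suppresses ketene dimerisation.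

Step 14
Reactants: 22 7-(benzyloxy)-5-hydroxy-8-methoxy-3-(methoxymethoxy)-2-[3-methoxy-4-(methoxymethoxy)phenyl]-4H-chromen-4-one
Product: 23 5,7-dihydroxy-8-methoxy-3-(methoxymethoxy)-2-[3-methoxy-4-(methoxymethoxy)phenyl]-4H-chromen-4-one
Conditions: H2 (1 atm), 10% Pd/C, EtOAc, rt
Reagents that add atoms: none
Why: Catalytic hydrogenolysis cleaves only the benzylic C–O bond, since the MOM acetals, the methyl ethers and the tetrasubstituted C2=C3 bond of the flavone are inert at one atmosphere.

Step 15
Reactants: 23 5,7-dihydroxy-8-methoxy-3-(methoxymethoxy)-2-[3-methoxy-4-(methoxymethoxy)phenyl]-4H-chromen-4-one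
Product: 24 5-hydroxy-8-methoxy-3-(methoxymethoxy)-2-[3-methoxy-4-(methoxymethoxy)phenyl]-7-[(3-methylbut-2-en-1-yl)oxy]-4H-chromen-4-one
Conditions: prenyl bromide (1.1 equiv), K2CO3 (1.2 equiv), acetone, rt → 40 °C
Reagents that add atoms: prenyl bromide (1-bromo-3-methylbut-2-ene), CC(C)=CCBr
Why: Williamson etherification is selective for the acidic 7-OH (vinylogous acid) because the 5-OH is held in a hydrogen bond to the C4 carbonyl and is not deprotonated by carbonate.

Step 16
Reactants: 24 5-hydroxy-8-methoxy-3-(methoxymethoxy)-2-[3-methoxy-4-(methoxymethoxy)phenyl]-7-[(3-methylbut-2-en-1-yl)oxy]-4H-chromen-4-one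
Product: 25 3,5-dihydroxy-2-(4-hydroxy-3-methoxyphenyl)-8-methoxy-7-[(3-methylbut-2-en-1-yl)oxy]-4H-chromen-4-one (target, CNP0210396.0)
Conditions: conc HCl (cat), MeOH–THF, rt → 40 °C
Reagents that add atoms: none
Why: Acid-catalysed transacetalisation to methanol removes the two MOM groups, which as acetals of acidic hydroxyls ionise far more easily than the allylic ether, so a catalytic acid charge at low temperature should spare the prenyl group.

**Compound list**
1 | vanillin | COc1cc(C=O)ccc1O | starting material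
2 | 3-methoxy-4-(methoxymethoxy)benzaldehyde | COCOc1ccc(C=O)cc1OC | intermediate
3 | furan | c1ccoc1 | starting material
4 | 2-lithiofuran | [Li]c1ccco1 | intermediate
5 | (±)-furan-2-yl[3-methoxy-4-(methoxymethoxy)phenyl]methanol | COCOc1ccc(C(O)c2ccco2)cc1OC | intermediate
6 | 6-hydroxy-2-[3-methoxy-4-(methoxymethoxy)phenyl]-2H-pyran-3(6H)-one (racemic, anomer mixture) | COCOc1ccc(C2OC(O)C=CC2=O)cc1OC | intermediate
7 | 6-methoxy-2-[3-methoxy-4-(methoxymethoxy)phenyl]-2H-pyran-3(6H)-one (diastereomer mixture) | COCOc1ccc(C2OC(OC)C=CC2=O)cc1OC | intermediate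
8 | 2-methoxy-4-[3-methoxy-4-(methoxymethoxy)phenyl]-3,7-dioxabicyclo[4.1.0]heptan-5-one (diastereomer mixture) | COCOc1ccc(C2OC(OC)C3OC3C2=O)cc1OC | intermediate
9 | 3-hydroxy-2-(4-hydroxy-3-methoxyphenyl)-4H-pyran-4-one | COc1cc(-c2occc(=O)c2O)ccc1O | intermediate
10 | 3-(methoxymethoxy)-2-[3-methoxy-4-(methoxymethoxy)phenyl]-4H-pyran-4-one | COCOc1ccc(-c2occc(=O)c2OCOC)cc1OC | intermediate
11 | {5-(methoxymethoxy)-6-[3-methoxy-4-(methoxymethoxy)phenyl]-4-oxo-4H-pyran-2-yl}zinc chloride | COCOc1ccc(-c2oc([Zn]Cl)cc(=O)c2OCOC)cc1OC | intermediate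
12 | 6-iodo-3-(methoxymethoxy)-2-[3-methoxy-4-(methoxymethoxy)phenyl]-4H-pyran-4-one | COCOc1ccc(-c2oc(I)cc(=O)c2OCOC)cc1OC | intermediate
13 | squaric acid | OC1=C(O)C(=O)C1=O | starting material
14 | dibenzyl squarate | O=C1C(=O)C(OCc2ccccc2)=C1OCc1ccccc1 | intermediate
15 | (±)-2,3-bis(benzyloxy)-4-hydroxycyclobut-2-en-1-one | O=C1C(OCc2ccccc2)=C(OCc2ccccc2)C1O | intermediate
16 | 3-(benzyloxy)cyclobut-3-ene-1,2-dione (benzyl semisquarate) | O=C1C=C(OCc2ccccc2)C1=O | intermediate
17 | {5-(methoxymethoxy)-6-[3-methoxy-4-(methoxymethoxy)phenyl]-4-oxo-4H-pyran-2-yl}magnesium chloride | COCOc1ccc(-c2oc([Mg]Cl)cc(=O)c2OCOC)cc1OC | intermediate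
18 | (±)-3-(benzyloxy)-4-hydroxy-4-{5-(methoxymethoxy)-6-[3-methoxy-4-(methoxymethoxy)phenyl]-4-oxo-4H-pyran-2-yl}cyclobut-2-en-1-one | COCOc1c(-c2ccc(OCOC)c(OC)c2)oc(C2(O)C(OCc3ccccc3)=CC2=O)cc1=O | intermediate
19 | (±)-3-(benzyloxy)-4-methoxy-4-{5-(methoxymethoxy)-6-[3-methoxy-4-(methoxymethoxy)phenyl]-4-oxo-4H-pyran-2-yl}cyclobut-2-en-1-one | COCOc1c(-c2ccc(OCOC)c(OC)c2)oc(C2(OC)C(OCc3ccccc3)=CC2=O)cc1=O | intermediate
20 | (Z)-3-(benzyloxy)-4-methoxy-4-{5-(methoxymethoxy)-6-[3-methoxy-4-(methoxymethoxy)phenyl]-4-oxo-4H-pyran-2-yl}buta-1,3-dien-1-one (dienylketene) | O=C=C/C(OCc1ccccc1)=C(/OC)c1cc(=O)c(OCOC)c(-c2ccc(OCOC)c(OC)c2)o1 | intermediate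
21 | (±)-7-(benzyloxy)-8-methoxy-3-(methoxymethoxy)-2-[3-methoxy-4-(methoxymethoxy)phenyl]-4aH-chromene-4,5-dione | COCOC1=C(c2ccc(OCOC)c(OC)c2)OC2=C(OC)C(OCc3ccccc3)=CC(=O)C2C1=O | intermediate
22 | 7-(benzyloxy)-5-hydroxy-8-methoxy-3-(methoxymethoxy)-2-[3-methoxy-4-(methoxymethoxy)phenyl]-4H-chromen-4-one | COCOc1c(-c2ccc(OCOC)c(OC)c2)oc2c(OC)c(OCc3ccccc3)cc(O)c2c1=O | intermediate
23 | 5,7-dihydroxy-8-methoxy-3-(methoxymethoxy)-2-[3-methoxy-4-(methoxymethoxy)phenyl]-4H-chromen-4-one | COCOc1c(-c2ccc(OCOC)c(OC)c2)oc2c(OC)c(O)cc(O)c2c1=O | intermediate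
24 | 5-hydroxy-8-methoxy-3-(methoxymethoxy)-2-[3-methoxy-4-(methoxymethoxy)phenyl]-7-[(3-methylbut-2-en-1-yl)oxy]-4H-chromen-4-one | COCOc1c(-c2ccc(OCOC)c(OC)c2)oc2c(OC)c(OCC=C(C)C)cc(O)c2c1=O | intermediate
25 | 3,5-dihydroxy-2-(4-hydroxy-3-methoxyphenyl)-8-methoxy-7-[(3-methylbut-2-en-1-yl)oxy]-4H-chromen-4-one | COc1cc(-c2oc3c(OC)c(OCC=C(C)C)cc(O)c3c(=O)c2O)ccc1O | target

**Step count**
Total step count: 16. Longest linear sequence: 14 (steps 1–8 and 11–16, from vanillin). The squarate branch (steps 9 and 10) joins at step 11.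

**Steps most likely to fail**

Step 13. The dienylketene may be consumed by dimerisation or by capture with traces of water. It may also simply reclose and slowly decompose if 6π closure onto the electron-poor, weakly aromatic pyranone bond is slow. This bond is the one variable without a direct model among the alkenyl and heteroaryl arms used so far. The fallback buys ring A instead of building it and sets out from 2.
- Claisen–Schmidt condensation (KOH, EtOH, rt) with commercial 1-[2,4-bis(benzyloxy)-6-hydroxyphenyl]ethanone should give the chalcone (E)-1-[2,4-bis(benzyloxy)-6-hydroxyphenyl]-3-[3-methoxy-4-(methoxymethoxy)phenyl]prop-2-en-1-one F1.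
- Algar–Flynn–Oyamada oxidation (H2O2, NaOH, MeOH) closes ring C to 5,7-bis(benzyloxy)-3-hydroxy-2-[3-methoxy-4-(methoxymethoxy)phenyl]-4H-chromen-4-one F2.
- MOMCl and iPr2NEt give 5,7-bis(benzyloxy)-3-(methoxymethoxy)-2-[3-methoxy-4-(methoxymethoxy)phenyl]-4H-chromen-4-one F3.
- NIS in DMF iodinates C8, the less hindered of the two doubly activated positions of a 5,7-dialkoxyflavone, to give 5,7-bis(benzyloxy)-8-iodo-3-(methoxymethoxy)-2-[3-methoxy-4-(methoxymethoxy)phenyl]-4H-chromen-4-one F4.
- Ullmann-type methoxylation (NaOMe, CuBr, DMF–MeOH, 110 °C) gives 5,7-bis(benzyloxy)-8-methoxy-3-(methoxymethoxy)-2-[3-methoxy-4-(methoxymethoxy)phenyl]-4H-chromen-4-one F5.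
- Hydrogenolysis of both benzyl ethers (H2, Pd/C, EtOAc) comes back to the route at 23.

Step 11. The exchange reagent may attack C6 with loss of iodide. The magnesiated pyranone may condense with itself before it meets the dione, or it may add in conjugate fashion to the unsubstituted vinyl carbon of 16. The fallback gives up the halide, the exchange and the basic carbanion altogether. It sets out from 10, which is zincated as in step 8 to the stable, non-basic organozinc 11. In place of iodine, 16 and anhydrous MgCl2 are added (THF, −20 °C → rt), so that reactivity comes from Lewis-acid activation of the strained ketone carbonyl rather than from the nucleophile. Work-up with aq NH4Cl comes back to the route at 18, one step earlier. No compound outside the list is made (F0).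

Step 16. Acid may ionise the allylic C–O bond of the 7-prenyl ether (loss of the prenyl group, or hydration of its double bond) in competition with cleavage of the slower 4'-O acetal. The fallback moves all acid treatment ahead of the prenylation and ends under base. It sets out from 22.
- HCl in MeOH (50 °C) removes both MOM groups to give 7-(benzyloxy)-3,5-dihydroxy-2-(4-hydroxy-3-methoxyphenyl)-8-methoxy-4H-chromen-4-one F6.
- Ac2O, pyridine and DMAP give the triacetate 4-[3,5-diacetoxy-7-(benzyloxy)-8-methoxy-4-oxo-4H-chromen-2-yl]-2-methoxyphenyl acetate F7.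
- Hydrogenolysis (H2, Pd/C, EtOAc) frees the 7-OH in 4-(3,5-diacetoxy-7-hydroxy-8-methoxy-4-oxo-4H-chromen-2-yl)-2-methoxyphenyl acetate F8.
- A neutral Mitsunobu etherification (3-methylbut-2-en-1-ol, PPh3, DIAD, THF, 0 °C) gives 4-{3,5-diacetoxy-8-methoxy-7-[(3-methylbut-2-en-1-yl)oxy]-4-oxo-4H-chromen-2-yl}-2-methoxyphenyl acetate F9.
- Methanolysis (K2CO3 cat, MeOH, 0 °C) comes back to the route at 25.

**Further compounds**
F1 | step 13 | (E)-1-[2,4-bis(benzyloxy)-6-hydroxyphenyl]-3-[3-methoxy-4-(methoxymethoxy)phenyl]prop-2-en-1-one | COCOc1ccc(/C=C/C(=O)c2c(O)cc(OCc3ccccc3)cc2OCc2ccccc2)cc1OC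
F2 | step 13 | 5,7-bis(benzyloxy)-3-hydroxy-2-[3-methoxy-4-(methoxymethoxy)phenyl]-4H-chromen-4-one | COCOc1ccc(-c2oc3cc(OCc4ccccc4)cc(OCc4ccccc4)c3c(=O)c2O)cc1OC
F3 | step 13 | 5,7-bis(benzyloxy)-3-(methoxymethoxy)-2-[3-methoxy-4-(methoxymethoxy)phenyl]-4H-chromen-4-one | COCOc1ccc(-c2oc3cc(OCc4ccccc4)cc(OCc4ccccc4)c3c(=O)c2OCOC)cc1OC
F4 | step 13 | 5,7-bis(benzyloxy)-8-iodo-3-(methoxymethoxy)-2-[3-methoxy-4-(methoxymethoxy)phenyl]-4H-chromen-4-one | COCOc1ccc(-c2oc3c(I)c(OCc4ccccc4)cc(OCc4ccccc4)c3c(=O)c2OCOC)cc1OC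
F5 | step 13 | 5,7-bis(benzyloxy)-8-methoxy-3-(methoxymethoxy)-2-[3-methoxy-4-(methoxymethoxy)phenyl]-4H-chromen-4-one | COCOc1ccc(-c2oc3c(OC)c(OCc4ccccc4)cc(OCc4ccccc4)c3c(=O)c2OCOC)cc1OC
F0 | step 11 | none | none
F6 | step 16 | 7-(benzyloxy)-3,5-dihydroxy-2-(4-hydroxy-3-methoxyphenyl)-8-methoxy-4H-chromen-4-one | COc1cc(-c2oc3c(OC)c(OCc4ccccc4)cc(O)c3c(=O)c2O)ccc1O
F7 | step 16 | 4-[3,5-diacetoxy-7-(benzyloxy)-8-methoxy-4-oxo-4H-chromen-2-yl]-2-methoxyphenyl acetate | COc1cc(-c2oc3c(OC)c(OCc4ccccc4)cc(OC(C)=O)c3c(=O)c2OC(C)=O)ccc1OC(C)=O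
F8 | step 16 | 4-(3,5-diacetoxy-7-hydroxy-8-methoxy-4-oxo-4H-chromen-2-yl)-2-methoxyphenyl acetate | COc1cc(-c2oc3c(OC)c(O)cc(OC(C)=O)c3c(=O)c2OC(C)=O)ccc1OC(C)=O
F9 | step 16 | 4-{3,5-diacetoxy-8-methoxy-7-[(3-methylbut-2-en-1-yl)oxy]-4-oxo-4H-chromen-2-yl}-2-methoxyphenyl acetate | COc1cc(-c2oc3c(OC)c(OCC=C(C)C)cc(OC(C)=O)c3c(=O)c2OC(C)=O)ccc1OC(C)=O
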